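The reading comes at 4.0 h, but J turns into G from the start, so in these flasks you should count the enzyme's work and not the hours.

    Q + J → L + J, rate k1*[Q]*[J]/(1 + ([Q]/Km1)) (Km1 = 9.8 mM, k1 = 67000 /M/h)
    J → G (k2 = 0.24 /h)

| setting | autumn | midnight | summer |
|---|---|---|---|
| Q | 30 mM | 30 mM | 30 mM |
| J | 0.035 mol% | 0.046 mol% | 0.059 mol% |
| time | 4.0 h | 4.0 h | 4.0 h |

* which of these there is most of at the end, counted by the Q in it, autumn (L / Q)
* which of these there is most of at the end, counted by the Q in it, midnight (L / Q)
* which of these there is most of at the end, counted by the Q in it, summer (L / Q)
* amount of the one of these that there is most of at the end, in percent of the Q charged, autumn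
* amount of the one of these that there is most of at the end, in percent of the Q charged, midnight
* amount of the one of these that there is most of at the end, in percent of the Q charged, summer

**Working time.** J decays exponentially at 0.24 /h, and integrating that decay makes the run worth 2.57 h of full-strength J. Multiply this by the charged c_J and the rate constant of step one, and you have each flask's budget: 1.81 in autumn, 2.38 at midnight and 3.05 in summer.

**The price.** Divide the Michaelis–Menten rate law by c_Q and integrate. The budget spent equals the logarithm of charged c_Q over present c_Q, plus the drop in c_Q over Km. Charged c_Q over Km is 3.06, so for this charge, converting half costs ln 2 plus half of that ratio, 2.22. This is the price of half, the budget at which L equals Q at the end.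

**The bracket.** The rate sinks as Q goes, so holding the starting rate overstates L. Budget over 1 plus the ratio gives ceilings of 44.5%, 58.5% and 75.1% for autumn, midnight and summer. Holding the starting denominator while c_Q falls understates L, which gives floors of 35.9%, 44.3% and 52.8%.

Midnight straddles half, so compare budgets. Autumn's is less than the price, while midnight's and summer's are more.

**Tightening.** At half, the slope of the price against conversion stands at the ratio plus 2, and this slope rises with conversion. A straight line from half therefore overstates L a little, and the ceilings drop to 41.8%, 53.0% and 66.3%. I commit to Q leading autumn with at least 58.2%, and to L leading midnight and summer.

**The flask.** The forecast says Q at 58.4% in autumn, L at 53% at midnight and L at 65.1% in summer, holding that “the substrate inhibition term holds the rate well down until Q falls”, and each value stands inside the bracket. The simulation gives Q at 58.5% in autumn, L at 53.0% at midnight and L at 65.2% in summer, inside the bracket and on the side of half that the budgets named.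

**Why autumn falls short.** Autumn's L stays below half mainly because of the term in c_Q in the denominator of step one: with that term taken away, autumn's L rises from 41.5% to 83.6%, and L leads there.

Now take midnight with 0.028 mol% of J. Its budget is 1.45, less than the price 2.22, so Q should lead, with L at most 34.7%. The flask gives Q in the lead, with L at 33.8%.

The rate constants are made up; the result is computed.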